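**Retrosynthetic overview**

1. Ring C is formed last and in one flask: the only free carbon of ring A (C4a) is lithiated and acylated by an (S)-β-silyloxy Weinreb amide that carries ring B (C4a–C4). The unmasked C2 alkoxide then closes the pyranone by displacing fluoride at C8a (O1–C8a).
2. Enabling feature: in ring A, C8a is ortho to C4a (and so to the C4 carbonyl) and meta to both ring oxygens at C5 and C7. F–C8a=C4a–C4=O is therefore a vinylogous acyl fluoride; the same fluorine first directs metalation to C4a and then leaves, and the C2–O bond is never broken.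
3. Ring A is built from 5-fluororesorcinol bis-MOM ether by successive directed metalations: prenyl at C6 (between the two OMOM groups), iodine at C8, then Negishi coupling with a lavandulylzinc reagent.
4. Stereocenters: the lavandulyl center by Evans deconjugative alkylation (auxiliary control); C2 by Noyori transfer hydrogenation of a β-keto Weinreb amide (catalyst control).
5. Ring order: rings A and B enter as benzenes, ring C is closed in the key step, and global MOM removal ends the route.

Key step: step 13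

Remark on the chemistry: the (2R)-lavandulyl group of the target has the spatial arrangement of (S)-lavandulol, because replacing CH2OH by CH2Ar drops that carbon below isopropenyl in CIP rank. 5-Fluororesorcinol is taken as commercially available.

**Route**

Step 1
Reactants: 1 (4S)-4-benzyl-1,3-oxazolidin-2-one; 2 3-methylbut-2-enoyl chloride
Product: 4 (4S)-4-benzyl-3-(3-methylbut-2-enoyl)-1,3-oxazolidin-2-one, via lithium oxazolidinide 3 (not isolated)
Conditions: n-BuLi, THF, −78 °C; then 2, −78 → 0 °C
Reagents that add atoms: none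
Why: N-acylation of the lithiated Evans oxazolidinone by an acid chloride is fast at low temperature and leaves the auxiliary stereocenter untouched.

Step 2
Reactants: 4 (4S)-4-benzyl-3-(3-methylbut-2-enoyl)-1,3-oxazolidin-2-one; 5 1-bromo-3-methylbut-2-ene (prenyl bromide)
Product: 7 (4S)-4-benzyl-3-[(2S)-5-methyl-2-(prop-1-en-2-yl)hex-4-enoyl]-1,3-oxazolidin-2-one, via sodium dienolate 6 (not isolated)
Conditions: NaHMDS, THF, −78 °C; then 5, −78 → −40 °C
Reagents that add atoms: none
Why: Evans asymmetric alkylation run as a deconjugative α-alkylation: γ-deprotonation gives the sodium-chelated (Z)-dienolate, which should react at the α-carbon on the face opposite the benzyl group and so set the (2S) center.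

Step 3
Reactants: 7 (4S)-4-benzyl-3-[(2S)-5-methyl-2-(prop-1-en-2-yl)hex-4-enoyl]-1,3-oxazolidin-2-one
Product: 8 (2S)-5-methyl-2-(prop-1-en-2-yl)hex-4-en-1-ol [(S)-lavandulol]
Conditions: LiBH4, H2O (1 equiv), Et2O, 0 °C
Reagents that add atoms: none
Why: Reductive cleavage of the N-acyl oxazolidinone by lithium borohydride should release the primary alcohol without epimerisation or alkene migration and return the auxiliary.

Step 4
Reactants: 8 (S)-lavandulol
Product: 9 (3S)-3-(iodomethyl)-2,6-dimethylhepta-1,5-diene [(S)-lavandulyl iodide]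
Conditions: I2, PPh3, imidazole, CH2Cl2, 0 °C → rt
Reagents that add atoms: iodine, II
Why: Appel-type iodination proceeds by SN2 at the CH2 group only, so the adjacent stereocenter is not touched.

Step 5
Reactants: 10 5-fluorobenzene-1,3-diol (5-fluororesorcinol)
Product: 11 1-fluoro-3,5-bis(methoxymethoxy)benzene
Conditions: MOMCl, i-Pr2NEt, CH2Cl2, 0 °C → rt
Reagents that add atoms: chloromethyl methyl ether, COCCl
Why: Williamson-type O-alkylation of both phenols gives the bis-MOM ether that serves as protecting and metalation-directing group.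

Step 6
Reactants: 11 1-fluoro-3,5-bis(methoxymethoxy)benzene; 5 prenyl bromide
Product: 13 5-fluoro-1,3-bis(methoxymethoxy)-2-(3-methylbut-2-en-1-yl)benzene, via aryllithium 12 (not isolated)
Conditions: n-BuLi, THF, −40 °C; then CuI (10 mol %), 5, −78 °C → rt
Reagents that add atoms: none
Why: Directed ortho-metalation should take place at the C–H flanked by the two chelating MOM ethers (para to fluorine), and copper-catalysed SN2 allylation of the aryllithium then installs the prenyl group.

Step 7
Reactants: 13 5-fluoro-1,3-bis(methoxymethoxy)-2-(3-methylbut-2-en-1-yl)benzene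
Product: 15 1-fluoro-2-iodo-3,5-bis(methoxymethoxy)-4-(3-methylbut-2-en-1-yl)benzene, via aryllithium 14 (not isolated)
Conditions: s-BuLi, THF, −78 °C; then I2, −78 °C
Reagents that add atoms: iodine, II
Why: A second directed ortho-metalation at one of the two equivalent C–H positions flanked by fluorine and OMOM, held at −78 °C to prevent loss of LiF, is followed by iodinolysis of the aryllithium.

Step 8
Reactants: 9 (S)-lavandulyl iodide; 15 1-fluoro-2-iodo-3,5-bis(methoxymethoxy)-4-(3-methylbut-2-en-1-yl)benzene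
Product: 17 1-fluoro-3,5-bis(methoxymethoxy)-4-(3-methylbut-2-en-1-yl)-2-[(2R)-5-methyl-2-(prop-1-en-2-yl)hex-4-en-1-yl]benzene, via lavandulylzinc iodide 16 (not isolated)
Conditions: 9, Zn dust, LiCl, THF, 40 °C; then 15, Pd(OAc)2 (2 mol %), SPhos (4 mol %), THF, 50 °C
Reagents that add atoms: none
Why: Negishi sp3–sp2 cross-coupling of the primary alkylzinc iodide under a bulky biarylphosphine ligand, which should favour reductive elimination over β-hydride elimination so that the β-stereocenter is retained.

Step 9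
Reactants: 18 methyl 2,4-dihydroxybenzoate
Product: 19 methyl 2,4-bis(methoxymethoxy)benzoate
Conditions: MOMCl, i-Pr2NEt, Bu4NI (cat.), CH2Cl2, reflux
Reagents that add atoms: chloromethyl methyl ether, COCCl
Why: MOM ether formation by O-alkylation of both phenols, the hydrogen-bonded 2-OH needing iodide catalysis and heat.

Step 10
Reactants: 19 methyl 2,4-bis(methoxymethoxy)benzoate; 20 N-methoxy-N-methylacetamide
Product: 22 3-[2,4-bis(methoxymethoxy)phenyl]-N-methoxy-N-methyl-3-oxopropanamide, via lithium enolate 21 (not isolated)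
Conditions: 20 (2.2 equiv), LDA (2.2 equiv), THF, −78 °C; then 19, −78 → 0 °C; aq NH4Cl
Reagents that add atoms: none
Why: Crossed Claisen condensation of the amide enolate with the non-enolisable aryl ester, in which the β-keto amide is deprotonated as it forms and so cannot add a second time.

Step 11
Reactants: 22 3-[2,4-bis(methoxymethoxy)phenyl]-N-methoxy-N-methyl-3-oxopropanamide
Product: 23 (3S)-3-[2,4-bis(methoxymethoxy)phenyl]-3-hydroxy-N-methoxy-N-methylpropanamide
Conditions: RuCl[(S,S)-TsDPEN](p-cymene) (1 mol %), HCO2H/Et3N (5:2), EtOAc, 35 °C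
Reagents that add atoms: none
Why: Noyori asymmetric transfer hydrogenation of the aryl ketone, in which the (S,S)-TsDPEN–Ru hydride should deliver hydrogen to the face that gives the (S)-benzylic carbinol (same sense as acetophenone to (S)-1-phenylethanol) while the amide carbonyl is not reduced.

Step 12
Reactants: 23 (3S)-3-[2,4-bis(methoxymethoxy)phenyl]-3-hydroxy-N-methoxy-N-methylpropanamide
Product: 24 (3S)-3-[2,4-bis(methoxymethoxy)phenyl]-N-methoxy-N-methyl-3-[(triethylsilyl)oxy]propanamide
Conditions: TESCl, imidazole, CH2Cl2, 0 °C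
Reagents that add atoms: chlorotriethylsilane, CC[Si](Cl)(CC)CC
Why: Silylation of the secondary alcohol gives a fluoride-labile ether that should survive the aryllithium of the next step.

Step 13
Reactants: 17 1-fluoro-3,5-bis(methoxymethoxy)-4-(3-methylbut-2-en-1-yl)-2-[(2R)-5-methyl-2-(prop-1-en-2-yl)hex-4-en-1-yl]benzene; 24 (3S)-3-[2,4-bis(methoxymethoxy)phenyl]-N-methoxy-N-methyl-3-[(triethylsilyl)oxy]propanamide
Product: 29 (2S)-2-[2,4-bis(methoxymethoxy)phenyl]-5,7-bis(methoxymethoxy)-6-(3-methylbut-2-en-1-yl)-8-[(2R)-5-methyl-2-(prop-1-en-2-yl)hex-4-en-1-yl]-2,3-dihydro-4H-chromen-4-one, via aryllithium 25 (not isolated), via lithium hemiaminal 26 (not isolated), via silyloxy ketone 27 (not isolated), via ammonium alkoxide 28 (not isolated)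
Conditions: 17, s-BuLi, THF, −78 °C; 24, −78 °C; AcOH (1 equiv), −78 °C; then TBAF (1.2 equiv), −40 °C → rt; pH 7 buffer
Reagents that add atoms: none
Why: The last ring C–H of 17 (C4a) lies between fluorine and an OMOM group, so s-BuLi should lithiate it selectively at −78 °C (directed ortho-metalation), and the aryllithium adds to the Weinreb amide to give a chelated hemiaminal that cannot over-add and that acetic acid collapses to the 2-fluoroaryl ketone. Fluoride then removes the triethylsilyl group and the C2 alkoxide attacks C8a of the vinylogous acyl fluoride F–C8a=C4a–C4=O by addition–elimination (SNAr through a Meisenheimer-type enolate), closing the pyranone ring in a formal 6-endo-trig mode with loss of fluoride. The closest known reaction types are the acylation of ortho-lithiated fluoroarenes with Weinreb amides and the intramolecular SNAr etherification of 2-fluoroaryl ketones by alkoxides. No new stereocenter is formed: C2 keeps the (S) configuration set in step 11 because its C–O bond is never broken (the oxygen is the nucleophile), and the lavandulyl center is remote from all reacting sites. The step needs ring closure to outrun retro-aldol cleavage and E1cB dehydration of the β-alkoxy ketone, which the ortho carbonyl, the meta (non-donating) position of both OMOM groups relative to C8a, fluoride as nucleofuge and the six-membered transition state should secure; attack at C8a rather than C5 follows from fluoride being a far better leaving group than an alkoxide.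

Step 14
Reactants: 29 (2S)-2-[2,4-bis(methoxymethoxy)phenyl]-5,7-bis(methoxymethoxy)-6-(3-methylbut-2-en-1-yl)-8-[(2R)-5-methyl-2-(prop-1-en-2-yl)hex-4-en-1-yl]-2,3-dihydro-4H-chromen-4-one
Product: 30 Kushenol B, (2S)-2-(2,4-dihydroxyphenyl)-5,7-dihydroxy-6-(3-methylbut-2-en-1-yl)-8-[(2R)-5-methyl-2-(prop-1-en-2-yl)hex-4-en-1-yl]-2,3-dihydro-4H-chromen-4-one
Conditions: 3 M HCl (aq), MeOH, 40 °C
Reagents that add atoms: none
Why: Acid-catalysed acetal exchange (MOM solvolysis) in methanol should free the four phenols at a temperature mild enough for the prenyl and isopropenyl double bonds and the C2 center to survive.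

**Compound list**

1 | (4S)-4-benzyl-1,3-oxazolidin-2-one | O=C1N[C@@H](Cc2ccccc2)CO1 | starting material
2 | 3-methylbut-2-enoyl chloride | CC(C)=CC(Cl)=O | starting material
3 | lithium (4S)-4-benzyl-2-oxo-1,3-oxazolidin-3-ide | [Li]N1[C@@H](Cc2ccccc2)COC1=O | intermediate
4 | (4S)-4-benzyl-3-(3-methylbut-2-enoyl)-1,3-oxazolidin-2-one | CC(C)=CC(=O)N1[C@@H](Cc2ccccc2)COC1=O | intermediate
5 | 1-bromo-3-methylbut-2-ene (prenyl bromide) | CC(C)=CCBr | starting material
6 | sodium (Z)-dienolate of 4 | C=C(C)/C=C(\O[Na])N1[C@@H](Cc2ccccc2)COC1=O | intermediate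
7 | (4S)-4-benzyl-3-[(2S)-5-methyl-2-(prop-1-en-2-yl)hex-4-enoyl]-1,3-oxazolidin-2-one | C=C(C)[C@H](CC=C(C)C)C(=O)N1[C@@H](Cc2ccccc2)COC1=O | intermediate
8 | (2S)-5-methyl-2-(prop-1-en-2-yl)hex-4-en-1-ol, (S)-lavandulol | C=C(C)[C@H](CC=C(C)C)CO | intermediate
9 | (3S)-3-(iodomethyl)-2,6-dimethylhepta-1,5-diene, (S)-lavandulyl iodide | C=C(C)[C@H](CC=C(C)C)CI | intermediate
10 | 5-fluorobenzene-1,3-diol (5-fluororesorcinol) | Oc1cc(O)cc(F)c1 | starting material
11 | 1-fluoro-3,5-bis(methoxymethoxy)benzene | COCOc1cc(F)cc(OCOC)c1 | intermediate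
12 | [4-fluoro-2,6-bis(methoxymethoxy)phenyl]lithium | [Li]c1c(OCOC)cc(F)cc1OCOC | intermediate
13 | 5-fluoro-1,3-bis(methoxymethoxy)-2-(3-methylbut-2-en-1-yl)benzene | COCOc1cc(F)cc(OCOC)c1CC=C(C)C | intermediate
14 | [6-fluoro-2,4-bis(methoxymethoxy)-3-(3-methylbut-2-en-1-yl)phenyl]lithium | [Li]c1c(F)cc(OCOC)c(CC=C(C)C)c1OCOC | intermediate
15 | 1-fluoro-2-iodo-3,5-bis(methoxymethoxy)-4-(3-methylbut-2-en-1-yl)benzene | Ic1c(F)cc(OCOC)c(CC=C(C)C)c1OCOC | intermediate
16 | [(2S)-5-methyl-2-(prop-1-en-2-yl)hex-4-en-1-yl]zinc iodide | C=C(C)[C@H](CC=C(C)C)C[Zn]I | intermediate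
17 | 1-fluoro-3,5-bis(methoxymethoxy)-4-(3-methylbut-2-en-1-yl)-2-[(2R)-5-methyl-2-(prop-1-en-2-yl)hex-4-en-1-yl]benzene | C=C(C)[C@H](CC=C(C)C)Cc1c(F)cc(OCOC)c(CC=C(C)C)c1OCOC | intermediate
18 | methyl 2,4-dihydroxybenzoate | COC(=O)c1ccc(O)cc1O | starting material
19 | methyl 2,4-bis(methoxymethoxy)benzoate | COCOc1ccc(C(=O)OC)c(OCOC)c1 | intermediate
20 | N-methoxy-N-methylacetamide | CC(=O)N(C)OC | starting material
21 | lithium enolate of N-methoxy-N-methylacetamide | C=C(O[Li])N(C)OC | intermediate
22 | 3-[2,4-bis(methoxymethoxy)phenyl]-N-methoxy-N-methyl-3-oxopropanamide | COCOc1ccc(C(=O)CC(=O)N(C)OC)c(OCOC)c1 | intermediate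
23 | (3S)-3-[2,4-bis(methoxymethoxy)phenyl]-3-hydroxy-N-methoxy-N-methylpropanamide | O[C@H](c1ccc(OCOC)cc1OCOC)CC(=O)N(C)OC | intermediate
24 | (3S)-3-[2,4-bis(methoxymethoxy)phenyl]-N-methoxy-N-methyl-3-[(triethylsilyl)oxy]propanamide | CC[Si](CC)(CC)O[C@H](c1ccc(OCOC)cc1OCOC)CC(=O)N(C)OC | intermediate
25 | {2-fluoro-4,6-bis(methoxymethoxy)-5-(3-methylbut-2-en-1-yl)-3-[(2R)-5-methyl-2-(prop-1-en-2-yl)hex-4-en-1-yl]phenyl}lithium | C=C(C)[C@H](CC=C(C)C)Cc1c(F)c([Li])c(OCOC)c(CC=C(C)C)c1OCOC | intermediate
26 | lithium hemiaminal (tetrahedral adduct of 25 to the amide carbonyl of 24; configuration at the new carbinol carbon undefined) | C=C(C)[C@H](CC=C(C)C)Cc1c(F)c(C(O[Li])(C[C@H](O[Si](CC)(CC)CC)c2ccc(OCOC)cc2OCOC)N(C)OC)c(OCOC)c(CC=C(C)C)c1OCOC | intermediate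
27 | (3S)-3-[2,4-bis(methoxymethoxy)phenyl]-1-{2-fluoro-4,6-bis(methoxymethoxy)-5-(3-methylbut-2-en-1-yl)-3-[(2R)-5-methyl-2-(prop-1-en-2-yl)hex-4-en-1-yl]phenyl}-3-[(triethylsilyl)oxy]propan-1-one | C=C(C)[C@H](CC=C(C)C)Cc1c(F)c(C(=O)C[C@H](O[Si](CC)(CC)CC)c2ccc(OCOC)cc2OCOC)c(OCOC)c(CC=C(C)C)c1OCOC | intermediate
28 | tetrabutylammonium (1S)-alkoxide of desilylated 27 | C=C(C)[C@H](CC=C(C)C)Cc1c(F)c(C(=O)C[C@H]([O-])c2ccc(OCOC)cc2OCOC)c(OCOC)c(CC=C(C)C)c1OCOC.CCCC[N+](CCCC)(CCCC)CCCC | intermediate
29 | (2S)-2-[2,4-bis(methoxymethoxy)phenyl]-5,7-bis(methoxymethoxy)-6-(3-methylbut-2-en-1-yl)-8-[(2R)-5-methyl-2-(prop-1-en-2-yl)hex-4-en-1-yl]-2,3-dihydro-4H-chromen-4-one | C=C(C)[C@H](CC=C(C)C)Cc1c(OCOC)c(CC=C(C)C)c(OCOC)c2c1O[C@H](c1ccc(OCOC)cc1OCOC)CC2=O | intermediate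
30 | Kushenol B | C=C(C)[C@H](CC=C(C)C)Cc1c(O)c(CC=C(C)C)c(O)c2c1O[C@H](c1ccc(O)cc1O)CC2=O | target

**Totals**

Total step count: 14.
Longest linear sequence: 7 steps (steps 1, 2, 3, 4, 8, 13, 14).

**Three steps most likely to fail**

1. Step 13. The β-alkoxy ketone may undergo retro-aldol cleavage or E1cB dehydration before the ring closes, which would cost material and erode the C2 configuration. The product may also ring-open and reclose under the basic fluoride, and the ortho-fluoroaryllithium may lose LiF before it is acylated. The fallback closes ring C at the chromone oxidation level, where no carbinol stereocenter or aldol linkage is exposed to base, and sets C2 afterwards. It sets out from 17: aryllithium 25 is quenched with N-methoxy-N-methylacetamide 20 to give the methyl ketone F1. Claisen condensation with ethyl formate (NaH, THF) and warming in DMF should give the chromone F2 by SNAr of the enolate oxygen at C8a. In parallel, 4-bromoresorcinol is protected (MOMCl, i-Pr2NEt) as 1-bromo-2,4-bis(methoxymethoxy)benzene F3 and converted (n-BuLi, B(OMe)3, aqueous work-up) into the boronic acid F4. Rhodium-catalysed asymmetric 1,4-addition of F4 to F2 (Hayashi–Miyaura type, Rh(I) with a chiral diene or bisphosphine, ligand antipode chosen for the 2S series) comes back to the route at 29.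

2. Step 8. Transmetalation and reductive elimination at the di-ortho-substituted arylpalladium may be slow, and β-hydride elimination of the alkylpalladium would reduce the arene and, through reinsertion, erode the adjacent stereocenter. The fallback inverts the polarity and avoids alkylpalladium species. It sets out from 15 and 8: iodine–magnesium exchange on 15 (i-PrMgCl·LiCl, THF, −40 °C) gives the arylmagnesium chloride F5, and (S)-lavandulol 8 is converted (TsCl, pyridine) into the tosylate F6. Copper-catalysed SN2 coupling of F5 with F6 (Li2CuCl4, THF, −20 °C → rt) comes back to the route at 17.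

3. Step 14. Under protic acid the C7 or C5 phenol may add to the isopropenyl or prenyl double bond (chroman formation), and acid-induced opening of the 2-(2,4-dihydroxyphenyl)chromanone may partly scramble C2. The fallback avoids protic acid by trans-protection. It sets out from 29: TMSOTf and 2,2′-bipyridyl (CH2Cl2, 0 °C) should exchange the four aryl MOM ethers for silyl ethers to give the tetrakis(trimethylsilyl) ether F7, which neutral hydrolysis (H2O, THF, rt) should convert into 30, where it rejoins the route.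

**Further compounds**

F1 | step 13 | 1-{2-fluoro-4,6-bis(methoxymethoxy)-5-(3-methylbut-2-en-1-yl)-3-[(2R)-5-methyl-2-(prop-1-en-2-yl)hex-4-en-1-yl]phenyl}ethan-1-one | C=C(C)[C@H](CC=C(C)C)Cc1c(F)c(C(C)=O)c(OCOC)c(CC=C(C)C)c1OCOC
F2 | step 13 | 5,7-bis(methoxymethoxy)-6-(3-methylbut-2-en-1-yl)-8-[(2R)-5-methyl-2-(prop-1-en-2-yl)hex-4-en-1-yl]-4H-chromen-4-one | C=C(C)[C@H](CC=C(C)C)Cc1c(OCOC)c(CC=C(C)C)c(OCOC)c2c1OC=CC2=O
F3 | step 13 | 1-bromo-2,4-bis(methoxymethoxy)benzene | COCOc1ccc(Br)c(OCOC)c1
F4 | step 13 | [2,4-bis(methoxymethoxy)phenyl]boronic acid | COCOc1ccc(B(O)O)c(OCOC)c1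
F5 | step 8 | [6-fluoro-2,4-bis(methoxymethoxy)-3-(3-methylbut-2-en-1-yl)phenyl]magnesium chloride | Cl[Mg]c1c(F)cc(OCOC)c(CC=C(C)C)c1OCOC
F6 | step 8 | (2S)-5-methyl-2-(prop-1-en-2-yl)hex-4-en-1-yl 4-methylbenzenesulfonate | C=C(C)[C@H](CC=C(C)C)COS(=O)(=O)c1ccc(C)cc1
F7 | step 14 | (2S)-6-(3-methylbut-2-en-1-yl)-8-[(2R)-5-methyl-2-(prop-1-en-2-yl)hex-4-en-1-yl]-2-[2,4-bis(trimethylsilyloxy)phenyl]-5,7-bis(trimethylsilyloxy)-2,3-dihydro-4H-chromen-4-one | C=C(C)[C@H](CC=C(C)C)Cc1c(O[Si](C)(C)C)c(CC=C(C)C)c(O[Si](C)(C)C)c2c1O[C@H](c1ccc(O[Si](C)(C)C)cc1O[Si](C)(C)C)CC2=O
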